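The constants set the contest: X takes G at 352 L mol⁻¹ s⁻¹ against 317 L mol⁻¹ s⁻¹ for D, while D slips to L at 0.408 s⁻¹ and Z opens at 0.0744 s⁻¹.

    Z ⇌ G (K1 = 0.277, k1 = 0.0744 s⁻¹)
    D + G → D.G (k2 = 317 L mol⁻¹ s⁻¹)
    X + G → X.G (k3 = 352 L mol⁻¹ s⁻¹)
    D ⇌ L (K4 = 1.35, k4 = 0.408 s⁻¹)
    D.G ⇌ J (K5 = 1.76, k5 = 0.00781 s⁻¹)

| flask | Z | D | X | time | remark |
|---|---|---|---|---|---|
| Saturday's | 20 mM | 1.00 equiv | 1.10 equiv | 15 s | a closed flask charged with all of it at once and left for 15 s |
| Sunday's | 20 mM | 1.00 equiv | 1.10 equiv (fed, over 15.0 s) | 15 s | a stirred flask in which X is dosed at a steady rate over 15.0 s without added volume, worked up at 15 s |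
| Tuesday's | 20 mM | 1.00 equiv | 1.10 equiv |  | one stirred flow tank at steady state, fed with the mixture as stated, mean residence time 15 s |
| Monday's | 20 mM (fed, over 15.0 s) | 1.00 equiv | 1.10 equiv | 15 s | all but Z at the start; Z goes in evenly over 15.0 s, the run ends at 15 s |

- the set-up with the highest share of D.G in all that became D.G or X.G or J, at the outlet or at the end ("none" if the first two lie within 2 percentage points) (Saturday's / Sunday's / Tuesday's / Monday's / none)
- share of D.G in all that became D.G or X.G or J, at the outlet or at the end, Saturday's
- share of D.G in all that became D.G or X.G or J, at the outlet or at the end, Sunday's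
- share of D.G in all that became D.G or X.G or J, at the outlet or at the end, Tuesday's
- share of D.G in all that became D.G or X.G or J, at the outlet or at the end, Monday's

- the stated concentrations are those of everything mixed, before any reaction; amounts are the same in each set-up
- the feed brings no volume worth counting
- run time (Saturday's): 15 s

I opened the meeting by noting that G is a short-lived intermediate at quasi-steady state, since by its step alone X removes G, as charged in Saturday's, with a half-life of 0.090 s, far shorter than the 9.3 s of Z, and that D goes to L faster than Z opens, with a half-life of 1.7 s, so each G is shared out by the [D] and [X] of its moment. With D in equilibrium with L and X as charged, I put the figure at 25.8% and named it the capture share, the constant of D + G times [D] over that product plus the constant of X + G times [X].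

For Monday's I proposed going round once more: Z fed evenly and opening at its forward rate has put about 7.95 mM through G by the end, which takes [X] to 16.1 mM and [D] to 7.64 mM, and these put back give 29.9%. I took the mean of the two rounds, removed the 5.86% of the D side that I reckoned goes to J over about half the run, and committed to 26.2% for Monday's. For Sunday's I pointed out that with half of X fed, and none of it counted as spent, the first round already reads 41.1%, more than the opening figure, so I named Sunday's as best.

The author of the forecast also chose Sunday's, arguing that “X is scarce early, so D takes most G while D is still high”, and tabled 49.6% for it, against 29% for Saturday's, 29% for Tuesday's and 26.4% for Monday's.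

The simulation names Sunday's, at 48.1%, with Saturday's at 28.9%, Tuesday's at 29.0% and Monday's at 26.6%. In Monday's flask the loss of D to L had 72% of its turnover behind it by 1.50 s, when capture by X had 1.1% of its own, and the end readings of D and X, 37.1% and 74.7% of their charges, give a capture share of 28.9%, against my 29.9%. Monday's neighbour charged with 2.80 equiv of X, for which 25.8% rescaled to that charge reads 12.0%, gave 12.2%, below the forecast's low end of 25% for Monday's.

The numbers are assumed.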